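5 questions stand on 4 flasks, in which substrate joins partner reversibly to product, while partner dissolves from a solid reagent up to its solubility c_s.

| setting | north-east | south-east | south-west | north |
|---|---|---|---|---|
| substrate | 0.10 M | 0.10 M | 0.10 M | 0.10 M |
| solid reagent | 0.100 M | 0.100 M | 0.100 M | 0.100 M |
| temperature | −5 °C | −35 °C | 25 °C |  |
| time | 80 min | 80 min | 80 min | 80 min |
| remark |  |  |  | at 25 °C until 40 min, from then on at −35 °C |

- the flask with the highest amount of product, in percent of the substrate charged ("all alike" if they lie within 1.5 percentage points) (north-east / south-east / south-west / north / all alike)
- final product, as a percentage of the substrate charged, in north-east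
- final product, as a percentage of the substrate charged, in south-east
- final product, as a percentage of the substrate charged, in south-west
- final product, as a percentage of the substrate charged, in north

- as a solid, counted per litre of solution: solid reagent
- all constants are for 25 °C and move with temperature by the activation energies and enthalpies
- at the start none of the solid reagent is in solution

    substrate + partner ⇌ product (K1 = 4.7 M⁻¹, k1 = 13 M⁻¹ min⁻¹, Ea1 = 38.0 kJ mol⁻¹, ΔH1 = −61.0 kJ mol⁻¹)
    solid reagent ⇌ partner, rate k2*(cs2 - [partner]) while solid is left; crystals form when [partner] > cs2 (cs2 = 46 mM, k2 = 0.11 min⁻¹)
    (constants at 25 °C)

While solid lies in a flask at equilibrium, partner stands at c_s. Dividing the forward rate by the back rate then removes time and leaves product over free substrate equal to the saturation ratio S = K·c_s, with K the equilibrium constant: 0.216 at 25 °C. The saturation ratio holds while the demand on the solid, product plus c_s, stays below the charge.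

In south-west, product starts with zero slope, since no partner is there, while partner rises at 5.06 mM min⁻¹. Product in south-west then follows partner, because its relaxation half-life at saturation, 0.206 min, is shorter than the dissolving half-life 6.30 min. Each unit dissolved in south-west is shared between free partner and product, which puts the knee near 9.26 min. The south-west level is S/(1+S), or 17.8%, and the demand 0.0638 M is less than the charge 0.100 M, so solid remains.

In north-east, S grows to 3.39. The north-east demand 0.123 M exceeds the charge, so in this reckoning the solid dissolves entirely and equal charges equilibrate. Free partner in north-east comes to 0.0307 M, below c_s, and product to 69.3%. The north-east level is reached in the time, since the relaxation half-life 3.96 min and the dissolving of the charge at the rate with partner at that level, about 59.3 min, both stay below 80 min.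

At −35 °C, S is 106, but substrate's forward half-life with partner at c_s is 55.1 min, so 80 min holds fewer than 2 of these half-lives, and time counts there. With partner taken at c_s, the upper figures are 63.4% in south-east and 50.3% in north, which starts cold from the south-west level. North-east therefore comes out highest.

The forecast names north-east, with 69.3% in north-east, 53.5% in south-east, 17.8% in south-west and 47% in north, its cold values lying below the upper figures above, and says that “the larger K uses up all the solid”.

The flasks give 69.3% in north-east, 53.6% in south-east, 17.8% in south-west and 46.6% in north, so north-east holds the most product.

In south-west, the relaxation half-life at the end, both ways together, is 0.156 min, short against 80 min, and product over substrate reads 0.217 against S = 0.216. In the neighbour repeating south-west at 0 °C, S is 2.06, and the demand 0.113 M exceeds the charge, so equal charges equilibrate and free partner comes to 0.0374 M. The computed neighbour holds partner at 0.0374 M, solid reagent at 0% of its charge and product at 62.6% of the substrate charged.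

All constants come from no measurement; what happens was integrated by code.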